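## Structural features

The target, 2-(2,4-dihydroxy-6-pentylphenoxy)-4-methoxy-6-pentanoylbenzoic acid (C24H30O7), consists of two benzene rings joined only by an ether oxygen between a6 and b1; it has no stereocentre, so no configuration has to be set and no stereocentres adjoin. Ring A is an olivetol unit (pentyl at a1, hydroxyls at a3 and a5) with one more oxygen at a6. Ring B carries the ether at b1, methoxy at b3, a pentanoyl group at b5 and the carboxyl at b6, so b1, b6 and b5 form a contiguous trisubstituted edge. The ether oxygen is flanked by pentyl and hydroxyl on ring A and by the carboxyl on ring B, and this tri-ortho-substituted diaryl ether is the real difficulty, because direct coupling of two such arenes is demanding. The fragile groups are the electron-rich ring A once its phenols are free, the a5 hydroxyl ortho to the ether (under base it can migrate ring B by a Smiles rearrangement or lactonise onto the b6 carboxyl), the reducible aryl ketone, and the 2-acylbenzoic acid, which equilibrates with its cyclic lactol. The key step exploits the pattern of ring B: the oxygens at b1 and b3 are meta, b2 and b4 are unsubstituted, and b5 and b6 bear adjacent carbonyl groups. The b1–b2–b3–b4 unit is therefore the C6–C5–C4–C3 diene of a 6-aryloxy-4-methoxy-2-pyrone, and b5–b6 is the triple bond of a masked 4-oxooct-2-ynoate, so the a6–O–b1 bond can be made on the pyrone before ring B exists.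

## Logic of the disconnections

22 ⇒ 21. Two C–O bonds of a 1,3-dioxolane are added back to the carbonyl carbon on b5. The ketone is unmasked last because it would compete with the ester for control of the ring-forming step and is reducible under hydrogenolysis. The gain is that 21 has only one conjugating acceptor on ring B. The forward step must be a hydrolysis mild enough for free phenols and the diaryl ether; dilute aqueous acid, helped by the neighbouring carboxylic acid, should meet that.

21 ⇒ 20. Three O–CH2Ph bonds are reinstated, at the a3 and a5 oxygens and at the carboxyl oxygen. A benzyl ester at b6, rather than a simple alkyl ester, means the di-ortho-substituted benzoate never has to be saponified and no base meets a compound with a free a5 hydroxyl. Debenzylating before the ketal is removed means no aryl ketone is exposed to hydrogen. One neutral operation replaces three. The demand is that three unhindered benzylic C–O bonds are cleaved faster than the fully substituted benzylic ketal.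

20 ⇒ 13 + 18. Ring B is cut at b4–b5 and b6–b1 and a CO2 bridge is put back between b1 and b4 (transient adduct 19). This removes the whole b1/b6/b5 array at once and places the ether oxygen on a pyrone carbon, so the crowded linkage is never made between two benzene rings. Both 13 and 18 are a few steps from simple materials. The forward step must be regioselective (pyrone C3 to the ketal-bearing alkyne carbon) and must tolerate forcing heat.

13 ⇒ 7 + 12. The O–b1 bond (pyrone C6–O) is cut. C6 of 12 is a flat, unhindered carbon at the acyl chloride oxidation level, so a hindered phenoxide can reach it by addition–elimination. The gain is two fragments of similar size, one carrying all of ring A. The demand is that the phenoxide of 7 substitutes at C6 and does not consume a second equivalent by opening the lactone.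

12 ⇒ 11 ⇒ 8 (through 10 and 9). The O–CH3 bond is cut first. Then, after a carboxyl group is added back at C3, the C3–C4 and O1–C2 bonds are cut to give two molecules of 8. One three-carbon building block thus supplies a pyrone with chlorine at C6 and oxygen at C4. The demands are methylation on the 4-oxygen and survival of the vinylic chloride through hydrolysis and decarboxylation.

7 ⇒ 5 ⇒ 3 ⇒ 1 + 2 (through 6 and 4). The a6–O bond is traced to an a6–CHO bond, the formyl carbon is removed, and the two O–benzyl bonds are cut, which calls for two molecules of 2. Direct hydroxylation at a6 would not be selective, whereas formylation is directed para to one ether and ortho to the other. The demands are that formylation avoids the position between the two benzyloxy groups and that the aryl group, not hydride, migrates in the peracid step.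

18 ⇒ 16 ⇒ 15 ⇒ 14 (through 17). The bond from the alkyne terminus to the carboxyl carbon is cut, then the two ketal C–O bonds, then the carbinol oxidation level is lowered. The ester comes last so that ketalisation is done on a simple ynone and not on a doubly activated 4-oxo-ynoate. The demands are ketalisation without conjugate addition and acylation of the acetylide without double addition.

## Other disconnections considered

Alternative 1: The cut runs through ring A (a6–a1 and a4–a5). Ring A is grown as a cyclohexane-1,3-dione on the carbon that already carries the ether oxygen, and ring B is carried as a butylphthalide, with the b5 carbonyl at the alcohol level. In the forward key step NaOMe in MeOH would add the malonate carbon of dimethyl 2-[(3-butyl-5-methoxy-1-oxo-1,3-dihydroisobenzofuran-7-yl)oxy]propanedioate A1 to the β-carbon of (E)-non-3-en-2-one A2. The methyl ketone enolate would then close onto one malonate ester to give the dioxocyclohexanecarboxylate A3 as a mixture of diastereomers.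
- In favour: the a6–O bond is made by alkylation at an sp3 malonate carbon. This is a simpler and more certain C–O bond formation than step 6 of the chosen plan, and on this point the alternative is the better one. The partners are cheap, nothing is heated strongly, and the pattern of ring A follows from connectivity alone.
- Against: a tertiary aryloxymalonate anion must add to a β-alkyl enone and create a quaternary carbon beside a tertiary one, which is readily reversed. Methoxide can also open the lactone of A1.
- Comparison: A3 is at the wrong oxidation level on both rings. The angular ester must be removed, the dione dehydrogenated, and the phthalide carbon oxidised back to the ketone with an electron-rich ring A present. That is at least four further steps with two oxidations, against two non-oxidative steps after step 10. Mechanistically it is a reversible ionic cascade, whereas the chosen plan is made irreversible by loss of CO2. It is also longer, because A1 needs a separately built ring B phenol.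

Alternative 2: The cut again lies in ring A, but four bonds are made at once (a1–a2, a2–a3, a4–a5, a5–a6). Irradiation of 3-{[(3-butyl-5-methoxy-1-oxo-1,3-dihydroisobenzofuran-7-yl)oxy]methylidene}-1-diazooctan-2-one A4 would trigger a Wolff rearrangement to an aryloxy-substituted vinylketene. This would add benzyl ethynyl ether A5 in a (2+2) cycloaddition; four-electron ring opening, six-electron closure and tautomerisation would then give the phenol A6.
- In favour: regiochemistry is fixed by the order of pericyclic events and not by a frontier orbital bias, so on regiocontrol it is at least the equal of the chosen plan. It forms four bonds in one operation against two in step 10. The ether oxygen is again carried in from an enol ether.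
- Against: A4 would need regioselective hydroxymethylenation of an unsymmetrical ketone, enol aryl ether formation and a diazo transfer on a base-sensitive substrate. A5 is thermally labile. The β-aryloxy group donates into the vinylketene and should make it less electrophilic toward the ynol ether.
- Comparison: A6 still holds ring B as a phthalide, so a late benzylic oxidation in the presence of an electron-rich ring A is needed, followed by debenzylation. The step count would be well above that of the chosen plan, which keeps both rings at the correct oxidation level throughout.

Alternative 3: The cut lies in ring B at b5–b6 and b3–b4. Base would condense dimethyl 3-[2,4-bis(benzyloxy)-6-pentylphenoxy]pent-2-enedioate A7 with 1-(2-butyl-1,3-dioxolan-2-yl)ethan-1-one A8. A Knoevenagel condensation at the ketone carbonyl would be followed by attack of the methyl carbon on the far ester, giving the phenol A9.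
- In favour: it uses the same phenol 7 and the same kind of ether formation (addition–elimination on a β-chloro unsaturated ester) as the chosen plan, so the two are equal there. The anion of A7 is symmetric, so no regiochemical question arises. The chemistry is ionic at moderate temperature instead of 160 °C, and in that respect it is better.
- Against: the ketone of A8 is flanked by a fully substituted ketal carbon and is a poor Knoevenagel acceptor. A7 is a β-aryloxy acrylate from which an alkoxide base can expel the aryloxide, and both partners can self-condense.
- Comparison: A9 has the same skeleton as 20 but a free hydroxyl at b3 and a methyl ester. Methylation, ketal removal, saponification of a di-ortho-substituted benzoate and hydrogenolysis would follow, four steps against two.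

Key step: step 10

Remark: the 2-acylbenzoic acid 22 is expected to equilibrate with its cyclic lactol tautomer; the open keto acid is taken as the compound to be delivered. Compound 14 is used as the racemate, since its stereocentre is destroyed in step 7.

## Route

Step 1
Reactants: 1 olivetol (5-pentylbenzene-1,3-diol); 2 benzyl bromide (two molecules)
Product: 3 1,3-bis(benzyloxy)-5-pentylbenzene
Conditions: BnBr (2.2 equiv), K2CO3, DMF, 60 °C
Reagents that add atoms: benzyl bromide (the second molecule), BrCc1ccccc1
Why: Twofold Williamson ether synthesis; each phenol is alkylated by one molecule of the reactive benzylic bromide, and O-alkylation dominates in a polar aprotic solvent.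

Step 2
Reactants: 3 1,3-bis(benzyloxy)-5-pentylbenzene
Product: 5 2,4-bis(benzyloxy)-6-pentylbenzaldehyde, via aryl iminium chloride 4 (not isolated)
Conditions: POCl3, DMF, 0 °C to 70 °C; then aq. NaOAc, rt
Reagents that add atoms: N,N-dimethylformamide, CN(C)C=O; water, O
Why: Vilsmeier–Haack formylation; the chloroiminium ion attacks the position para to one benzyloxy group and ortho to the other, the site between the two benzyloxy groups being more hindered, and the iminium salt is hydrolysed on work-up.

Step 3
Reactants: 5 2,4-bis(benzyloxy)-6-pentylbenzaldehyde
Product: 7 2,4-bis(benzyloxy)-6-pentylphenol, via aryl formate 6 (not isolated)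
Conditions: mCPBA, CH2Cl2, 0 °C to rt; aq. NaHCO3 wash; then K2CO3 (cat.), MeOH, rt
Reagents that add atoms: 3-chloroperoxybenzoic acid, OOC(=O)c1cccc(Cl)c1
Why: Baeyer–Villiger (Dakin-type) oxidation; the electron-rich aryl group migrates in preference to hydride, and the formate is removed by methanolysis.

Step 4
Reactants: 8 malonyl dichloride (two molecules)
Product: 11 6-chloro-4-hydroxy-2H-pyran-2-one, via pyranone acid chloride 9 (not isolated), via pyranone carboxylic acid 10 (not isolated)
Conditions: neat, rt, several days (HCl vented); then H2O, 1,4-dioxane, rt to 80 °C
Reagents that add atoms: malonyl dichloride (the second molecule), O=C(Cl)CC(=O)Cl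
Why: Known self-condensation of malonyl dichloride: C-acylation of one molecule by a second and O-acylative ring closure with loss of HCl give 9; its acid chloride is hydrolysed to the vinylogous β-keto acid 10, which decarboxylates on warming, while the vinylic chloride is far less reactive toward water.

Step 5
Reactants: 11 6-chloro-4-hydroxy-2H-pyran-2-one
Product: 12 6-chloro-4-methoxy-2H-pyran-2-one
Conditions: Me2SO4, K2CO3, acetone, rt
Reagents that add atoms: dimethyl sulfate, COS(=O)(=O)OC
Why: O-alkylation of the acidic 4-hydroxyl of a 4-hydroxy-2-pyrone; with a hard methylating agent and carbonate in acetone the 4-methoxy-2-pyrone should prevail over the 2-methoxy-4-pyrone isomer.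

Step 6
Reactants: 7 2,4-bis(benzyloxy)-6-pentylphenol; 12 6-chloro-4-methoxy-2H-pyran-2-one (1.2 equiv)
Product: 13 6-[2,4-bis(benzyloxy)-6-pentylphenoxy]-4-methoxy-2H-pyran-2-one
Conditions: Cs2CO3, MeCN (dry), N2, 0 °C to rt
Reagents that add atoms: none
Why: Addition–elimination (nucleophilic vinylic substitution) at C6 of 12, a doubly vinylogous acyl chloride: the phenoxide adds to give a dienolate delocalised onto the C2 carbonyl oxygen and chloride leaves; attack at C2 would open the ring to a ketene that can reclose to the same product, and the flat C6 carbon is open to the di-ortho-substituted phenoxide.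

Step 7
Reactants: 14 hept-1-yn-3-ol (racemic)
Product: 15 hept-1-yn-3-one
Conditions: CrO3, H2SO4, H2O, acetone, 0 °C
Reagents that add atoms: none
Why: Jones oxidation of a secondary propargylic alcohol to the ynone, fast at 0 °C and without effect on the terminal alkyne; the stereocentre is removed.

Step 8
Reactants: 15 hept-1-yn-3-one
Product: 16 2-butyl-2-ethynyl-1,3-dioxolane
Conditions: Me3SiOCH2CH2OSiMe3, Me3SiOTf (cat.), CH2Cl2, −78 °C to −20 °C; pyridine quench
Reagents that add atoms: 1,2-bis(trimethylsilyloxy)ethane, C[Si](C)(C)OCCO[Si](C)(C)C
Why: Noyori ketalisation; the silylated diol and catalytic silyl triflate form the dioxolane under aprotic conditions at low temperature, which avoids conjugate addition of free ethylene glycol to the terminal ynone.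

Step 9
Reactants: 16 2-butyl-2-ethynyl-1,3-dioxolane
Product: 18 benzyl 3-(2-butyl-1,3-dioxolan-2-yl)prop-2-ynoate, via lithium acetylide 17 (not isolated)
Conditions: n-BuLi, THF, −78 °C; then added to ClCO2Bn, THF, −78 °C to 0 °C
Reagents that add atoms: benzyl chloroformate, O=C(Cl)OCc1ccccc1
Why: Deprotonation of the terminal alkyne and acylation of the acetylide by the chloroformate; inverse addition keeps the chloroformate in excess and suppresses double addition, and the ketal is inert to the base.

Step 10
Reactants: 13 6-[2,4-bis(benzyloxy)-6-pentylphenoxy]-4-methoxy-2H-pyran-2-one; 18 benzyl 3-(2-butyl-1,3-dioxolan-2-yl)prop-2-ynoate (2.5 equiv)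
Product: 20 benzyl 2-[2,4-bis(benzyloxy)-6-pentylphenoxy]-6-(2-butyl-1,3-dioxolan-2-yl)-4-methoxybenzoate, via bicyclic lactone 19 (not isolated)
Conditions: PhMe (dry, degassed), BHT (cat.), sealed tube, 160 °C
Reagents that add atoms: none
Why: The diene C3=C4–C5=C6 of 13 and the triple bond of 18 combine in a thermal normal-electron-demand (4+2) cycloaddition to the 2-oxabicyclo[2.2.2]octadienone 19, which loses CO2 by a retro-(4+2) reaction under the same conditions and so becomes the aromatic ring B. The closest known reaction type is the benzannulation of 4- and 6-oxygenated 2-pyrones with alkynoates, of which 13 is a new member of a known class. Ring B is closed by an intermolecular cycloaddition that forms b4–b5 and b6–b1 in one asynchronous event, the bond from pyrone C3 to the ester β-carbon being the more advanced; aromatisation is by cycloreversion and not by elimination, so the aryloxy group at b1 cannot be lost. The two bridgehead stereocentres of racemic 19 vanish with the CO2 and 20 has no stereocentre. The step needs regioselectivity: the ring oxygen and aryloxy group at C6 and the methoxy group at C4 all place the largest HOMO coefficient on C3, and because the ketone is masked as a ketal the ester is the only conjugating acceptor of 18, so its largest LUMO coefficient lies on the ketal-bearing carbon. This pairing puts the ketal at b5 and the ester at b6, and it also joins the crowded C6 to the flat ester-bearing carbon late on the reaction coordinate. Benzyl ethers, benzyl ester and dioxolane are inert to neutral heating, and BHT should suppress radical polymerisation of the ynoate.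

Step 11
Reactants: 20 benzyl 2-[2,4-bis(benzyloxy)-6-pentylphenoxy]-6-(2-butyl-1,3-dioxolan-2-yl)-4-methoxybenzoate
Product: 21 2-(2-butyl-1,3-dioxolan-2-yl)-6-(2,4-dihydroxy-6-pentylphenoxy)-4-methoxybenzoic acid
Conditions: H2 (1 atm), Pd/C, EtOAc, rt
Reagents that add atoms: none
Why: Catalytic hydrogenolysis cleaves the two aryl benzyl ethers and the benzyl ester at their O–CH2Ph bonds, away from the hindered carbonyl carbon; the ketone is still a dioxolane and cannot be reduced, and no base meets the freed a5 hydroxyl.

Step 12
Reactants: 21 2-(2-butyl-1,3-dioxolan-2-yl)-6-(2,4-dihydroxy-6-pentylphenoxy)-4-methoxybenzoic acid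
Product: 22 2-(2,4-dihydroxy-6-pentylphenoxy)-4-methoxy-6-pentanoylbenzoic acid
Conditions: 1 M HCl, THF, 40 °C
Reagents that add atoms: water, O
Why: Acid-catalysed hydrolysis of the dioxolane through an oxocarbenium ion, assisted by the neighbouring carboxylic acid; the diaryl ether and phenols tolerate dilute acid, and both positions ortho to the ether on ring A are occupied, so acid-induced xanthone formation is impossible.

## Compound list

1 | olivetol (5-pentylbenzene-1,3-diol) | CCCCCc1cc(O)cc(O)c1 | starting material
2 | benzyl bromide | BrCc1ccccc1 | starting material
3 | 1,3-bis(benzyloxy)-5-pentylbenzene | CCCCCc1cc(OCc2ccccc2)cc(OCc2ccccc2)c1 | intermediate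
4 | N-{[2,4-bis(benzyloxy)-6-pentylphenyl]methylidene}-N-methylmethanaminium chloride | CCCCCc1cc(OCc2ccccc2)cc(OCc2ccccc2)c1C=[N+](C)C.[Cl-] | intermediate (not isolated)
5 | 2,4-bis(benzyloxy)-6-pentylbenzaldehyde | CCCCCc1cc(OCc2ccccc2)cc(OCc2ccccc2)c1C=O | intermediate
6 | 2,4-bis(benzyloxy)-6-pentylphenyl formate | CCCCCc1cc(OCc2ccccc2)cc(OCc2ccccc2)c1OC=O | intermediate (not isolated)
7 | 2,4-bis(benzyloxy)-6-pentylphenol | CCCCCc1cc(OCc2ccccc2)cc(OCc2ccccc2)c1O | intermediate
8 | malonyl dichloride | O=C(Cl)CC(=O)Cl | starting material
9 | 6-chloro-4-hydroxy-2-oxo-2H-pyran-3-carbonyl chloride | O=C(Cl)c1c(O)cc(Cl)oc1=O | intermediate (not isolated)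
10 | 6-chloro-4-hydroxy-2-oxo-2H-pyran-3-carboxylic acid | O=C(O)c1c(O)cc(Cl)oc1=O | intermediate (not isolated)
11 | 6-chloro-4-hydroxy-2H-pyran-2-one | Oc1cc(Cl)oc(=O)c1 | intermediate
12 | 6-chloro-4-methoxy-2H-pyran-2-one | COc1cc(Cl)oc(=O)c1 | intermediate
13 | 6-[2,4-bis(benzyloxy)-6-pentylphenoxy]-4-methoxy-2H-pyran-2-one | CCCCCc1cc(OCc2ccccc2)cc(OCc2ccccc2)c1Oc1cc(OC)cc(=O)o1 | intermediate
14 | hept-1-yn-3-ol (racemic) | CCCCC(O)C#C | starting material
15 | hept-1-yn-3-one | CCCCC(=O)C#C | intermediate
16 | 2-butyl-2-ethynyl-1,3-dioxolane | CCCCC1(C#C)OCCO1 | intermediate
17 | [(2-butyl-1,3-dioxolan-2-yl)ethynyl]lithium | CCCCC1(C#C[Li])OCCO1 | intermediate (not isolated)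
18 | benzyl 3-(2-butyl-1,3-dioxolan-2-yl)prop-2-ynoate | CCCCC1(OCCO1)C#CC(=O)OCc1ccccc1 | intermediate
19 | benzyl 1-[2,4-bis(benzyloxy)-6-pentylphenoxy]-5-(2-butyl-1,3-dioxolan-2-yl)-8-methoxy-3-oxo-2-oxabicyclo[2.2.2]octa-5,7-diene-6-carboxylate (racemic) | CCCCCc1cc(OCc2ccccc2)cc(OCc2ccccc2)c1OC12C=C(OC)C(C(=O)O1)C(C1(CCCC)OCCO1)=C2C(=O)OCc1ccccc1 | intermediate (not isolated)
20 | benzyl 2-[2,4-bis(benzyloxy)-6-pentylphenoxy]-6-(2-butyl-1,3-dioxolan-2-yl)-4-methoxybenzoate | CCCCCc1cc(OCc2ccccc2)cc(OCc2ccccc2)c1Oc1cc(OC)cc(C2(CCCC)OCCO2)c1C(=O)OCc1ccccc1 | intermediate
21 | 2-(2-butyl-1,3-dioxolan-2-yl)-6-(2,4-dihydroxy-6-pentylphenoxy)-4-methoxybenzoic acid | CCCCCc1cc(O)cc(O)c1Oc1cc(OC)cc(C2(CCCC)OCCO2)c1C(=O)O | intermediate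
22 | 2-(2,4-dihydroxy-6-pentylphenoxy)-4-methoxy-6-pentanoylbenzoic acid | CCCCCc1cc(O)cc(O)c1Oc1cc(OC)cc(C(=O)CCCC)c1C(=O)O | target

## Step count and least certain steps

Total step count: 12. Longest linear sequence: 7 steps (1, 2, 3, 6, 10, 11, 12).

Step 10 (key step). The most likely failure is a bimolecular cycloaddition at the crowded C6 terminus that is too slow, so that thermal ring opening or hydrolytic loss of the aryloxypyrone and polymerisation of the ynoate win; erosion of regioselectivity is a second risk. The fallback makes the ether bond after ring B. It sets out from 12 and 18 and returns at 20. Heating 12 with 18 (1,2-dichlorobenzene, 170 °C) should give, by the same cycloaddition and CO2 loss but with only a small chlorine at C6, benzyl 2-chloro-6-(2-butyl-1,3-dioxolan-2-yl)-4-methoxybenzoate F1. The aryl chloride ortho to the ester is then joined to 7 by a palladium-catalysed diaryl ether coupling (Pd(OAc)2, 2-di-tert-butylphosphino-2′,4′,6′-triisopropylbiphenyl, K3PO4, PhMe, 100 °C) to give 20; this coupling is itself demanding, but the ortho ester activates the chloride toward oxidative addition.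

Step 6. The most likely failure is acyl attack at C2 with ring opening and capture of a second phenoxide, together with slow substitution by the hindered phenoxide and hydrolytic loss of the ketene-acetal-like product on isolation. The fallback builds the pyrone on the aryl ester instead. It sets out from 7 and returns at 13, and it also makes the route independent of 11 and 12. Commercially listed dimethyl 3-methoxypent-2-enedioate is saponified (NaOH, then HCl) to (2E)-3-methoxypent-2-enedioic acid F2. Ac2O dehydrates this to 4-methoxy-2H-pyran-2,6(3H)-dione F3. Phenol 7 opens the anhydride at its non-conjugated carbonyl (Et3N, DMAP cat., CH2Cl2) to give (2E)-5-[2,4-bis(benzyloxy)-6-pentylphenoxy]-3-methoxy-5-oxopent-2-enoic acid F4. Cyclodehydration of F4 through its mixed anhydride ((CF3CO)2O, Et3N, CH2Cl2, 0 °C) closes the ester carbonyl oxygen onto the activated acid and gives 13. Double-bond isomers of F4 converge on the same pyrone.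

Step 4. The most likely failure is incomplete condensation with oligomerisation through chlorocarbonylketene, and partial loss of the vinylic chloride during the aqueous decarboxylation. The fallback intercepts the condensation product as a purifiable derivative. It sets out from 8 and returns at 11. Running the condensation in the presence of acetone should capture the acid chloride and the 4-hydroxyl as the crystalline acetonide 7-chloro-2,2-dimethyl-4H,5H-pyrano[4,3-d][1,3]dioxine-4,5-dione F5. After recrystallisation, warming F5 in aqueous 1,4-dioxane releases acetone and CO2 and gives 11.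

Step 11. The most likely failure is over-reduction by hydrogenolysis of the benzylic C–O bonds of the aryl dioxolane, or stalling at the hindered a5 benzyl ether. The fallback replaces hydrogenolysis by Lewis acid cleavage. It sets out from 20 and returns at 22, replacing steps 11 and 12. BCl3 with pentamethylbenzene as cation scavenger (CH2Cl2, −78 °C) should cleave both benzyl ethers and the benzyl ester, while the unchelated b3 methyl ether is expected to survive at this temperature. The dioxolane is opened by the same reagent and by the aqueous HCl/THF work-up, so 22 is obtained directly.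

## Further compounds

F1 | step 10 | benzyl 2-chloro-6-(2-butyl-1,3-dioxolan-2-yl)-4-methoxybenzoate | CCCCC1(OCCO1)c1cc(OC)cc(Cl)c1C(=O)OCc1ccccc1
F2 | step 6 | (2E)-3-methoxypent-2-enedioic acid | OC(=O)C/C(OC)=C\C(=O)O
F3 | step 6 | 4-methoxy-2H-pyran-2,6(3H)-dione | COC1=CC(=O)OC(=O)C1
F4 | step 6 | (2E)-5-[2,4-bis(benzyloxy)-6-pentylphenoxy]-3-methoxy-5-oxopent-2-enoic acid | CCCCCc1cc(OCc2ccccc2)cc(OCc2ccccc2)c1OC(=O)C/C(OC)=C\C(=O)O
F5 | step 4 | 7-chloro-2,2-dimethyl-4H,5H-pyrano[4,3-d][1,3]dioxine-4,5-dione | CC1(C)OC(=O)c2c(O1)cc(Cl)oc2=O
F0 | step 11 | none | none
A1 | alternative 1 | dimethyl 2-[(3-butyl-5-methoxy-1-oxo-1,3-dihydroisobenzofuran-7-yl)oxy]propanedioate (racemic) | COC(=O)C(Oc1cc(OC)cc2c1C(=O)OC2CCCC)C(=O)OC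
A2 | alternative 1 | (E)-non-3-en-2-one | CCCCC/C=C/C(C)=O
A3 | alternative 1 | methyl 1-[(3-butyl-5-methoxy-1-oxo-1,3-dihydroisobenzofuran-7-yl)oxy]-2,4-dioxo-6-pentylcyclohexane-1-carboxylate (mixture of diastereomers) | CCCCCC1CC(=O)CC(=O)C1(Oc1cc(OC)cc2c1C(=O)OC2CCCC)C(=O)OC
A4 | alternative 2 | 3-{[(3-butyl-5-methoxy-1-oxo-1,3-dihydroisobenzofuran-7-yl)oxy]methylidene}-1-diazooctan-2-one (racemic, either enol ether geometry) | CCCCCC(=COc1cc(OC)cc2c1C(=O)OC2CCCC)C(=O)C=[N+]=[N-]
A5 | alternative 2 | benzyl ethynyl ether | C#COCc1ccccc1
A6 | alternative 2 | 7-[4-(benzyloxy)-2-hydroxy-6-pentylphenoxy]-3-butyl-5-methoxyisobenzofuran-1(3H)-one (racemic) | CCCCCc1cc(OCc2ccccc2)cc(O)c1Oc1cc(OC)cc2c1C(=O)OC2CCCC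
A7 | alternative 3 | dimethyl 3-[2,4-bis(benzyloxy)-6-pentylphenoxy]pent-2-enedioate (either double-bond isomer) | CCCCCc1cc(OCc2ccccc2)cc(OCc2ccccc2)c1OC(CC(=O)OC)=CC(=O)OC
A8 | alternative 3 | 1-(2-butyl-1,3-dioxolan-2-yl)ethan-1-one | CCCCC1(OCCO1)C(C)=O
A9 | alternative 3 | methyl 2-[2,4-bis(benzyloxy)-6-pentylphenoxy]-6-(2-butyl-1,3-dioxolan-2-yl)-4-hydroxybenzoate | CCCCCc1cc(OCc2ccccc2)cc(OCc2ccccc2)c1Oc1cc(O)cc(C2(CCCC)OCCO2)c1C(=O)OC
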